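**Retrosynthetic overview**
1. Target 14 ⇒ global hydrogenolysis of 13. The ester C–O bond of 13 ⇒ cis-alcohol 9 + acid chloride 12 (D ring bought, its catechol masked as a diphenylmethylene ketal).
2. 9 ⇒ configurationally labile flavan-3-one 8. One asymmetric transfer hydrogenation with dynamic kinetic resolution sets C2 and C3 together.
3. 8 ⇒ 3,4-epoxyflavan 7 by epoxide-to-ketone (Meinwald) rearrangement.
4. 7 ⇒ salicylaldehyde 2 + styrylsulfonium salt 5. The O1–C2, C3–C4 and C3–O bonds form in one flask.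
5. Ring order: aromatic rings A, B and D are bought. The dioxole mask on D is made off-line. Pyran ring C and the oxirane form together in step 4, the oxirane is spent in step 5, and the dioxole falls in step 8.

Assumption: 3,4,5-tris(benzyloxy)benzaldehyde and 3-O-methylgallic acid are bought as catalogue chemicals, and the (R,R)-catalyst is assigned to the (2R,3R)-alcohol by analogy with aryl ketone reductions (its antipode is equally available).

**Step 1**
Reactants: 1 2,4,6-trihydroxybenzaldehyde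
Product: 2 4,6-bis(benzyloxy)-2-hydroxybenzaldehyde
Conditions: BnBr (2.05 equiv), K2CO3, DMF, 0 °C to rt
Reagents that add atoms: benzyl bromide, BrCc1ccccc1
Why: Williamson etherification stops after two alkylations because the last ortho hydroxyl is locked in a hydrogen bond to the aldehyde and is the least nucleophilic oxygen.

**Step 2**
Reactants: 3 3,4,5-tris(benzyloxy)benzaldehyde
Product: 4 3,4,5-tris(benzyloxy)styrene
Conditions: Ph3PCH3Br, KOtBu, THF, 0 °C to rt
Reagents that add atoms: methyltriphenylphosphonium bromide, C[P+](c1ccccc1)(c1ccccc1)c1ccccc1.[Br-]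
Why: Wittig methylenation of a non-enolisable aryl aldehyde leaves the benzyl ethers untouched.

**Step 3**
Reactants: 4 3,4,5-tris(benzyloxy)styrene
Product: 5 (E)-diphenyl{2-[3,4,5-tris(benzyloxy)phenyl]vinyl}sulfonium triflate
Conditions: Ph2SO, Tf2O, CH2Cl2, −78 °C; then 4, 2,6-di-tert-butylpyridine, −78 to −20 °C; precipitation with Et2O
Reagents that add atoms: diphenyl sulfoxide, O=S(c1ccccc1)c1ccccc1; triflic anhydride, O=S(=O)(OS(=O)(=O)C(F)(F)F)C(F)(F)F
Why: In this interrupted Pummerer-type alkene sulfonium formation the activated sulfoxide is attacked by the terminal alkene carbon, and the benzylic cation loses a proton to give the (E)-alkenylsulfonium salt, a known route from styrenes.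

**Step 4 (key step)**
Reactants: 2 4,6-bis(benzyloxy)-2-hydroxybenzaldehyde; 5 (E)-diphenyl{2-[3,4,5-tris(benzyloxy)phenyl]vinyl}sulfonium triflate
Product: 7 (±)-(2R*,3R*,4R*)-5,7-bis(benzyloxy)-3,4-epoxy-2-[3,4,5-tris(benzyloxy)phenyl]chroman, via sulfonium ylide 6 (not isolated)
Conditions: DBU (2 equiv), CH2Cl2 (0.05 M), 0 °C; buffer wash, filtration through basic alumina, used at once
Reagents that add atoms: none
Why: Proposed new method: the phenoxide of 2 adds to the β-carbon of 5 (oxa-Michael) to give ylide 6, whose carbanion attacks the neighbouring aldehyde to close the pyran ring, after which the anti-betaine expels Ph2S to close the oxirane (Johnson–Corey–Chaykovsky step), the closest known reaction being the epoxy-annulation of amino or hydroxy carbonyl compounds with diphenylvinylsulfonium triflate; the bulky sulfonium group should sit trans to the C2 aryl group and so predict the all-cis racemate, but any diastereomer serves because C3 and C4 lose their configuration and C2 is reset in step 5.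

**Step 5**
Reactants: 7 (±)-(2R*,3R*,4R*)-5,7-bis(benzyloxy)-3,4-epoxy-2-[3,4,5-tris(benzyloxy)phenyl]chroman
Product: 9 (2R,3R)-5,7-bis(benzyloxy)-2-[3,4,5-tris(benzyloxy)phenyl]chroman-3-ol, via flavan-3-one 8 (not isolated)
Conditions: Sc(OTf)3 (2 mol %), CH2Cl2, −20 °C; then RuCl[(R,R)-TsDPEN](mesitylene) (2 mol %), HCO2H–Et3N (1:1), 35 °C
Reagents that add atoms: none
Why: Proposed new method: the Lewis acid ionises the donor-activated benzylic C4–O bond and a 1,2-hydride shift (Meinwald rearrangement, known for chromene oxides) gives ketone 8, whose C2–H (α-keto, benzylic, α-aryloxy) epimerises through the enol in the amine-rich medium while the chiral Ru hydride reduces only the (2R)-ketone from the face opposite the aryl group, which sets the 2R,3R cis pair in one event; the closest known reactions are Noyori–Ikariya transfer hydrogenations with dynamic kinetic resolution of α-aryl cyclic ketones such as isoflavanones.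

**Step 6**
Reactants: 10 3-O-methylgallic acid (3,4-dihydroxy-5-methoxybenzoic acid)
Product: 12 7-methoxy-2,2-diphenyl-1,3-benzodioxole-5-carbonyl chloride, via ketal acid 11 (not isolated)
Conditions: Ph2CCl2 (1.2 equiv), Ph2O, 170 °C; then (COCl)2, cat. DMF, toluene, rt; crystallisation from heptane
Reagents that add atoms: dichlorodiphenylmethane, ClC(Cl)(c1ccccc1)c1ccccc1; oxalyl chloride, O=C(Cl)C(=O)Cl
Why: Ketalisation with the gem-dichloride masks the only vicinal diol pair in one stroke as a hydrogenolysable diphenylmethylene ketal, and Vilsmeier-type activation then turns the acid into its chloride without touching ketal or methyl ether.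

**Step 7**
Reactants: 9 (2R,3R)-5,7-bis(benzyloxy)-2-[3,4,5-tris(benzyloxy)phenyl]chroman-3-ol; 12 7-methoxy-2,2-diphenyl-1,3-benzodioxole-5-carbonyl chloride
Product: 13 (2R,3R)-5,7-bis(benzyloxy)-2-[3,4,5-tris(benzyloxy)phenyl]chroman-3-yl 7-methoxy-2,2-diphenyl-1,3-benzodioxole-5-carboxylate
Conditions: Et3N, DMAP (0.2 equiv), CH2Cl2, 0 °C to rt
Reagents that add atoms: none
Why: DMAP-catalysed acylation of the only free hydroxyl breaks no bond at C2 or C3, so both stereocentres are kept, as in the standard galloylation of protected epigallocatechin.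

**Step 8**
Reactants: 13 (2R,3R)-5,7-bis(benzyloxy)-2-[3,4,5-tris(benzyloxy)phenyl]chroman-3-yl 7-methoxy-2,2-diphenyl-1,3-benzodioxole-5-carboxylate
Product: 14 (−)-epigallocatechin 3-(3-methylgallate)
Conditions: H2 (1 atm), 20% Pd(OH)2/C, THF–MeOH, rt; filtration under N2
Reagents that add atoms: none
Why: Neutral catalytic hydrogenolysis cleaves the five benzyl ethers and both benzhydrylic C–O bonds of the ketal, while the ester, the methyl ether, the cyclic C2–O1 bond and the 2R,3R centres survive, as is usual for gallated catechins.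

**Compound list**
1 | 2,4,6-trihydroxybenzaldehyde | O=Cc1c(O)cc(O)cc1O | starting material
2 | 4,6-bis(benzyloxy)-2-hydroxybenzaldehyde | O=Cc1c(O)cc(OCc2ccccc2)cc1OCc1ccccc1 | intermediate
3 | 3,4,5-tris(benzyloxy)benzaldehyde | O=Cc1cc(OCc2ccccc2)c(OCc2ccccc2)c(OCc2ccccc2)c1 | starting material
4 | 3,4,5-tris(benzyloxy)styrene | C=Cc1cc(OCc2ccccc2)c(OCc2ccccc2)c(OCc2ccccc2)c1 | intermediate
5 | (E)-diphenyl{2-[3,4,5-tris(benzyloxy)phenyl]vinyl}sulfonium triflate | [O-]S(=O)(=O)C(F)(F)F.c1ccc(cc1)[S+](c1ccccc1)/C=C/c1cc(OCc2ccccc2)c(OCc2ccccc2)c(OCc2ccccc2)c1 | intermediate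
6 | β-aryloxy diphenylsulfonium ylide from 2 and 5 (racemic, not isolated) | O=Cc1c(OCc2ccccc2)cc(OCc2ccccc2)cc1OC([CH-][S+](c1ccccc1)c1ccccc1)c1cc(OCc2ccccc2)c(OCc2ccccc2)c(OCc2ccccc2)c1 | intermediate
7 | (±)-(2R*,3R*,4R*)-5,7-bis(benzyloxy)-3,4-epoxy-2-[3,4,5-tris(benzyloxy)phenyl]chroman (racemate, one enantiomer drawn) | O1[C@@H]2[C@H]1c1c(OCc3ccccc3)cc(OCc3ccccc3)cc1O[C@@H]2c1cc(OCc2ccccc2)c(OCc2ccccc2)c(OCc2ccccc2)c1 | intermediate
8 | 5,7-bis(benzyloxy)-2-[3,4,5-tris(benzyloxy)phenyl]chroman-3-one (C2 labile, not isolated) | O=C1Cc2c(OCc3ccccc3)cc(OCc3ccccc3)cc2OC1c1cc(OCc2ccccc2)c(OCc2ccccc2)c(OCc2ccccc2)c1 | intermediate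
9 | (2R,3R)-5,7-bis(benzyloxy)-2-[3,4,5-tris(benzyloxy)phenyl]chroman-3-ol | O[C@@H]1Cc2c(OCc3ccccc3)cc(OCc3ccccc3)cc2O[C@@H]1c1cc(OCc2ccccc2)c(OCc2ccccc2)c(OCc2ccccc2)c1 | intermediate
10 | 3-O-methylgallic acid | COc1cc(C(=O)O)cc(O)c1O | starting material
11 | 7-methoxy-2,2-diphenyl-1,3-benzodioxole-5-carboxylic acid (not isolated) | COc1cc(C(=O)O)cc2OC(c3ccccc3)(c3ccccc3)Oc12 | intermediate
12 | 7-methoxy-2,2-diphenyl-1,3-benzodioxole-5-carbonyl chloride | COc1cc(C(=O)Cl)cc2OC(c3ccccc3)(c3ccccc3)Oc12 | intermediate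
13 | (2R,3R)-5,7-bis(benzyloxy)-2-[3,4,5-tris(benzyloxy)phenyl]chroman-3-yl 7-methoxy-2,2-diphenyl-1,3-benzodioxole-5-carboxylate | COc1cc(C(=O)O[C@@H]2Cc3c(OCc4ccccc4)cc(OCc4ccccc4)cc3O[C@@H]2c2cc(OCc3ccccc3)c(OCc3ccccc3)c(OCc3ccccc3)c2)cc2OC(c3ccccc3)(c3ccccc3)Oc12 | intermediate
14 | (−)-epigallocatechin 3-(3-methylgallate), 2R,3R | COc1cc(C(=O)O[C@@H]2Cc3c(O)cc(O)cc3O[C@@H]2c2cc(O)c(O)c(O)c2)cc(O)c1O | target

**Total step count:** 8.
**Longest linear sequence:** 6 steps (3 → 4 → 5 → 7 → 9 → 13 → 14).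

**Steps most likely to fail**

Step 4. The β-aryl group lowers the acceptor strength of 5, the aldehyde of 2 is electron-rich, and 7 is acid-labile. The fallback builds the pyran ring first and adds the oxygen afterwards. It sets out from 3. Ethynylmagnesium bromide gives 1-[3,4,5-tris(benzyloxy)phenyl]prop-2-yn-1-ol F1. A Mitsunobu reaction with commercial 3,5-bis(benzyloxy)phenol gives the aryl propargyl ether F2. Gold(I)-catalysed 6-endo hydroarylation gives 5,7-bis(benzyloxy)-2-[3,4,5-tris(benzyloxy)phenyl]-2H-chromene F3. Dimethyldioxirane, attacking anti to the aryl group, gives the racemic 2,3-trans epoxide F4. The Lewis acid of step 5 rearranges F4, so the fallback comes back to the route at 8.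

Step 5. Racemisation of 8 may be slower than its reduction, or the catalyst may discriminate poorly, because 8 is not an aryl ketone. The fallback replaces catalyst control by substrate control plus classical resolution. It sets out from 8, isolated after the Sc(OTf)3 stage. L-Selectride attacks anti to the aryl group and gives the cis-alcohol as a racemate of 9 and its (2S,3S)-enantiomer F5. Esterification with (S)-O-methylmandelic acid (DCC, DMAP) gives the (2R,3R)-mandelate F6 and the (2S,3S)-mandelate F7, which are separated by crystallisation or chromatography. Methanolysis of F6 (K2CO3, MeOH–THF) comes back to the route at 9.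

Step 3. The activated sulfoxide may attack the electron-rich arene, or the acid may polymerise the styrene. The fallback builds the C–S bond by olefination and makes the sulfonium centre last. It sets out from 3 and bypasses 4. Horner–Wadsworth–Emmons reaction with diethyl (phenylthio)methylphosphonate (NaH, THF) gives (E)-phenyl 2-[3,4,5-tris(benzyloxy)phenyl]vinyl sulfide F8. Copper(II)-catalysed S-phenylation of F8 with diphenyliodonium triflate comes back to the route at 5.

**Further compounds**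
F1 | step 4 | 1-[3,4,5-tris(benzyloxy)phenyl]prop-2-yn-1-ol (racemic) | C#CC(O)c1cc(OCc2ccccc2)c(OCc2ccccc2)c(OCc2ccccc2)c1
F2 | step 4 | 3,5-bis(benzyloxy)phenyl 1-[3,4,5-tris(benzyloxy)phenyl]prop-2-ynyl ether (racemic) | C#CC(Oc1cc(OCc2ccccc2)cc(OCc2ccccc2)c1)c1cc(OCc2ccccc2)c(OCc2ccccc2)c(OCc2ccccc2)c1
F3 | step 4 | 5,7-bis(benzyloxy)-2-[3,4,5-tris(benzyloxy)phenyl]-2H-chromene (racemic) | C1=Cc2c(OCc3ccccc3)cc(OCc3ccccc3)cc2OC1c1cc(OCc2ccccc2)c(OCc2ccccc2)c(OCc2ccccc2)c1
F4 | step 4 | (±)-(2R*,3S*,4S*)-5,7-bis(benzyloxy)-3,4-epoxy-2-[3,4,5-tris(benzyloxy)phenyl]chroman (racemate, one enantiomer drawn) | O1[C@H]2[C@@H]1c1c(OCc3ccccc3)cc(OCc3ccccc3)cc1O[C@@H]2c1cc(OCc2ccccc2)c(OCc2ccccc2)c(OCc2ccccc2)c1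
F5 | step 5 | (2S,3S)-5,7-bis(benzyloxy)-2-[3,4,5-tris(benzyloxy)phenyl]chroman-3-ol | O[C@H]1Cc2c(OCc3ccccc3)cc(OCc3ccccc3)cc2O[C@H]1c1cc(OCc2ccccc2)c(OCc2ccccc2)c(OCc2ccccc2)c1
F6 | step 5 | (2R,3R)-5,7-bis(benzyloxy)-2-[3,4,5-tris(benzyloxy)phenyl]chroman-3-yl (S)-2-methoxy-2-phenylacetate | CO[C@@H](c1ccccc1)C(=O)O[C@@H]1Cc2c(OCc3ccccc3)cc(OCc3ccccc3)cc2O[C@@H]1c1cc(OCc2ccccc2)c(OCc2ccccc2)c(OCc2ccccc2)c1
F7 | step 5 | (2S,3S)-5,7-bis(benzyloxy)-2-[3,4,5-tris(benzyloxy)phenyl]chroman-3-yl (S)-2-methoxy-2-phenylacetate | CO[C@@H](c1ccccc1)C(=O)O[C@H]1Cc2c(OCc3ccccc3)cc(OCc3ccccc3)cc2O[C@H]1c1cc(OCc2ccccc2)c(OCc2ccccc2)c(OCc2ccccc2)c1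
F8 | step 3 | (E)-phenyl 2-[3,4,5-tris(benzyloxy)phenyl]vinyl sulfide | c1ccc(cc1)S/C=C/c1cc(OCc2ccccc2)c(OCc2ccccc2)c(OCc2ccccc2)c1
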